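**Retrosynthetic overview**
1. The target is a 2',8''-biflavone. The last steps only methylate O4' and unmask O5'' (peri methyl ether) and O7 (pivalate).
2. Key disconnection C2'–C8'': ring B of the acceptor flavone (fragment 2) is raised to the para-quinol level (1'-hydroxy-4'-oxocyclohexa-2',5'-dienyl). It is arylated by the C8''–H of 5,7,4'-trimethoxyflavone (fragment 1) with loss of water, with no halide or metal on either partner.
3. Enabling feature: C2' is meta to O4' and adjacent to C1'. In the dearomatised ring B it is therefore the β-carbon of the C4'=O dienone, and the 1'-OH is the leaving group that restores the arene. C8'' is the free carbon of the phloroglucinol-type ring A, between O1'' and the 7''-methoxy group.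
4. Both fragments come from apigenin: permethylation gives fragment 1, and oxidative dearomatisation followed by 7-O-acylation gives fragment 2.
5. Ring order: all six rings arrive with apigenin and none is built. Ring B of fragment 2 is dearomatised in step 2 and re-aromatised in step 4.

Key step: step 4

Assumption: the target SMILES carries no stereodescriptor, so the hindered C2'–C8'' axis is taken as configurationally unspecified and the biflavone is made as the racemate.
Locants: fragment 2 (acceptor flavone) carries 2–8 and 1'–6'. Fragment 1 (donor flavone) carries 2''–8'' and 1'''–6'''.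

Step 1
Reactants: 1 apigenin
Product: 2 5,7,4'-trimethoxyflavone
Conditions: MeI (6 equiv), K2CO3 (6 equiv), DMF, 50 °C
Reagents that add atoms: iodomethane, CI
Why: Exhaustive Williamson etherification, in which excess iodomethane and carbonate methylate the two free phenols and, on warming, also the hydrogen-bonded 5-hydroxyl group, which must be capped so that the later arylation goes to C8.

Step 2
Reactants: 1 apigenin
Product: 3 protoapigenone (2-(1-hydroxy-4-oxocyclohexa-2,5-dien-1-yl)-5,7-dihydroxychromen-4-one)
Conditions: PhI(OCOCF3)2 (2 equiv), MeCN–H2O 9:1, high dilution, 80 °C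
Reagents that add atoms: water, O
Why: Oxidative dearomatisation of a para-substituted phenol by a hypervalent iodine reagent with capture of the phenoxenium ion by water at C1', a reaction with direct precedent on 4'-hydroxyflavones, whose ring A is shielded from oxidation by conjugation to the pyranone carbonyl; C1' bears two identical ring arms and is no stereocentre.

Step 3
Reactants: 3 protoapigenone
Product: 4 7-O-pivaloylprotoapigenone
Conditions: t-BuCOCl (1.05 equiv), i-Pr2NEt (1.2 equiv), THF, 0 °C
Reagents that add atoms: pivaloyl chloride, CC(C)(C)C(=O)Cl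
Why: Chemoselective O-acylation of the only acidic, unhindered hydroxyl group (7-OH), because 5-OH is locked in a hydrogen bond to C4=O, 1'-OH is tertiary, and the hindered amine does not add to the dienone.

Step 4
Reactants: 2 5,7,4'-trimethoxyflavone; 4 7-O-pivaloylprotoapigenone
Product: 6 biflavone phenol (5,4'-dihydroxy-5'',7'',4'''-trimethoxy-7-pivaloyloxy-2',8''-biflavone), via conjugate adduct 5 (not isolated)
Conditions: 2 (2.5 equiv), CF3SO3H (0.2 equiv), (CF3)2CHOH–CH2Cl2 4:1, 0.4 M in 2, slow addition of 4, 25 → 50 °C
Reagents that add atoms: none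
Why: Proposed new method: hydrogen bonding by the fluorinated alcohol and the catalytic acid (buffered by the basic pyranone carbonyl of the excess donor 2) polarise the C4'=O group of the cross-conjugated dienone 4, C8'' of unprotonated 2 attacks the β-carbon C2' in a Friedel–Crafts-type conjugate addition, and the adduct 5, which in its dienol form is an arene hydrate, expels the 1'-hydroxyl group together with H2' as water, so that ring B re-aromatises irreversibly to the 4'-phenol 6. The closest known reaction types are the acid-promoted couplings of electron-rich arenes with para-quinols and with quinone monoketals in fluorinated alcohols, which likewise end in rearomatisation to a biaryl; new here are a flavone ring A as donor and a flavone-derived para-quinol as acceptor. No ring is closed and no lasting stereocentre is made: C2' and C6' of 4 are enantiotopic and give the same arene, the two stereocentres of 5 (C1', C2') vanish on dehydration, and the new axis forms as a racemate. On the acceptor the step needs attack meta to O4', which the dienone polarity dictates, while the electron-poor 4-oxochromen-2-yl group at C1' disfavours ionisation to a phenoxenium ion (the path to C3' products), and addition at C4' is reversible and cannot aromatise. On the donor it needs C8'' over C6'', secured by the cap on O5'': C6'' is then buttressed between two methoxy groups whereas C8'' has the tied-back ring oxygen O1'' as one neighbour, in line with the C8 selectivity of halogenation of 5,7-dimethoxyflavones. Between the two A rings it needs 2 to be the only nucleophile, secured by the 7-O-pivaloyl group and the chelated 5-OH, which make ring A of 4 and of 6 much less electron-rich, and helped by slow addition of 4 to excess 2, which also lets bimolecular capture outrun the dienone–phenol rearrangement.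

Step 5
Reactants: 6 biflavone phenol
Product: 7 4'-O-methyl biflavone (5-hydroxy-4',5'',7'',4'''-tetramethoxy-7-pivaloyloxy-2',8''-biflavone)
Conditions: MeI (1.5 equiv), K2CO3 (1.5 equiv), dry acetone, rt
Reagents that add atoms: iodomethane, CI
Why: Williamson etherification of the only unchelated phenol (4'-OH), in which stray methylation of the chelated 5-OH would be harmless because step 6 cleaves every peri methyl ether.

Step 6
Reactants: 7 4'-O-methyl biflavone
Product: 9 target biflavone (5,7,5''-trihydroxy-4',7'',4'''-trimethoxy-2',8''-biflavone), via 5''-phenol pivalate 8 (not isolated)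
Conditions: BCl3 (5 equiv), CH2Cl2, −78 → 0 °C; MeOH quench, concentrate; K2CO3, MeOH, rt; then dilute HCl
Reagents that add atoms: none
Why: Chelation-controlled ether cleavage, in which BCl3 bound to C4''=O removes only the peri 5''-methyl group through a six-membered boron chelate and leaves the three other aryl methyl ethers, followed by carbonate-promoted transesterification of the activated aryl pivalate under conditions too mild to open a pyranone ring.

**Compound list**
1 | apigenin (5,7-dihydroxy-2-(4-hydroxyphenyl)chromen-4-one) | O=c1cc(-c2ccc(O)cc2)oc2cc(O)cc(O)c12 | starting material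
2 | 5,7,4'-trimethoxyflavone | COc1ccc(cc1)-c1cc(=O)c2c(OC)cc(OC)cc2o1 | intermediate
3 | protoapigenone | O=C1C=CC(O)(C=C1)c1cc(=O)c2c(O)cc(O)cc2o1 | intermediate
4 | 7-O-pivaloylprotoapigenone | CC(C)(C)C(=O)Oc1cc(O)c2c(c1)oc(cc2=O)C1(O)C=CC(=O)C=C1 | intermediate
5 | conjugate adduct: 4-hydroxy-5-aryl-cyclohex-2-enone, with C2' bonded to C8'' (racemic diastereomer mixture, both stereocentres erased in the same step) | CC(C)(C)C(=O)Oc1cc(O)c2c(c1)oc(cc2=O)C1(O)C=CC(=O)CC1c1c(OC)cc(OC)c2c1oc(cc2=O)-c1ccc(OC)cc1 | intermediate
6 | biflavone phenol (5,4'-dihydroxy-5'',7'',4'''-trimethoxy-7-pivaloyloxy-2',8''-biflavone) | CC(C)(C)C(=O)Oc1cc(O)c2c(c1)oc(cc2=O)-c1ccc(O)cc1-c1c(OC)cc(OC)c2c1oc(cc2=O)-c1ccc(OC)cc1 | intermediate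
7 | 4'-O-methyl biflavone (5-hydroxy-4',5'',7'',4'''-tetramethoxy-7-pivaloyloxy-2',8''-biflavone) | CC(C)(C)C(=O)Oc1cc(O)c2c(c1)oc(cc2=O)-c1ccc(OC)cc1-c1c(OC)cc(OC)c2c1oc(cc2=O)-c1ccc(OC)cc1 | intermediate
8 | 5''-phenol pivalate (5,5''-dihydroxy-4',7'',4'''-trimethoxy-7-pivaloyloxy-2',8''-biflavone) | CC(C)(C)C(=O)Oc1cc(O)c2c(c1)oc(cc2=O)-c1ccc(OC)cc1-c1c(OC)cc(O)c2c1oc(cc2=O)-c1ccc(OC)cc1 | intermediate
9 | 8-[2-(5,7-dihydroxy-4-oxochromen-2-yl)-5-methoxyphenyl]-5-hydroxy-7-methoxy-2-(4-methoxyphenyl)chromen-4-one | COc1ccc(-c2cc(=O)c3c(O)cc(OC)c(-c4cc(OC)ccc4-c4cc(=O)c5c(O)cc(O)cc5o4)c3o2)cc1 | target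

**Step count:** 6 steps in total. The longest linear sequence is 5 steps (steps 2 to 6, from apigenin).

**Steps most likely to fail**

Step 4.
- Protonation of the donor's pyranone carbonyl may lower its nucleophilicity so far that acid-induced 1,2-shift (dienone–phenol rearrangement) or oligomerisation consumes the acceptor first.
- Attack may leak to C6''.
- The adduct may stall before dehydration.

The fallback uses known chemistry, sets out from 2 and comes back at 9.
- Compound 2 is iodinated at C8 (I2, AgO2CCF3, CH2Cl2, rt) to 8-iodo-5,7,4'-trimethoxyflavone F1.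
- Suzuki–Miyaura coupling with commercial (2-formyl-5-methoxyphenyl)boronic acid (Pd(OAc)2, SPhos, K3PO4, toluene–water, 90 °C) forms the same C2'–C8'' bond and gives the biaryl aldehyde F2.
- Claisen–Schmidt condensation with commercial 1-[2,4-bis(benzyloxy)-6-hydroxyphenyl]ethanone (KOH, EtOH, rt) gives the (E)-chalcone F3.
- Catalytic I2 in DMSO at 130 °C closes and dehydrogenates the second ring C to the 5,7-bis(benzyloxy)biflavone F4.
- BCl3 with pentamethylbenzene (CH2Cl2, −78 → 0 °C) removes both benzyl groups and the peri 5''-methyl group to give 9.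

Step 2. The electron-poor phenoxenium ion may be captured poorly by water and be lost to over-oxidation and polymerisation.

The fallback replaces the reagent oxidation by electrolysis with methanol capture. It sets out from 1 and comes back at 6.
- Constant-current anodic oxidation of 1 in methanol (graphite anode, Pt cathode, LiClO4, undivided cell) gives 1'-O-methylprotoapigenone F5.
- Acylation as in step 3 gives 7-O-pivaloyl-1'-O-methylprotoapigenone F6.
- Under the conditions of step 4 with 2, this passes through the 1'-methoxy adduct F7 and loses methanol instead of water to give 6.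

Step 5. Under carbonate the pivaloyl group may be transferred from O7 to the more nucleophilic 4'-phenolate. That would scramble the two oxygen atoms the step must tell apart.

The fallback avoids any phenolate. It sets out from 6 and comes back at 7. Mitsunobu etherification with methanol (PPh3, DIAD, THF, 0 °C → rt) activates the alcohol instead of the phenol under neutral conditions. It makes no new compound (F0).

**Further compounds**
F1 | step 4 | 8-iodo-5,7,4'-trimethoxyflavone | COc1ccc(cc1)-c1cc(=O)c2c(OC)cc(OC)c(I)c2o1
F2 | step 4 | 2-[5,7-dimethoxy-2-(4-methoxyphenyl)-4-oxochromen-8-yl]-4-methoxybenzaldehyde | COc1ccc(cc1)-c1cc(=O)c2c(OC)cc(OC)c(-c3cc(OC)ccc3C=O)c2o1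
F3 | step 4 | (E)-chalcone from F2 and 1-[2,4-bis(benzyloxy)-6-hydroxyphenyl]ethanone | COc1ccc(cc1)-c1cc(=O)c2c(OC)cc(OC)c(-c3cc(OC)ccc3/C=C/C(=O)c3c(O)cc(OCc4ccccc4)cc3OCc3ccccc3)c2o1
F4 | step 4 | 5,7-bis(benzyloxy)-4',5'',7'',4'''-tetramethoxy-2',8''-biflavone | COc1ccc(cc1)-c1cc(=O)c2c(OC)cc(OC)c(-c3cc(OC)ccc3-c3cc(=O)c4c(OCc5ccccc5)cc(OCc5ccccc5)cc4o3)c2o1
F5 | step 2 | 1'-O-methylprotoapigenone | COC1(C=CC(=O)C=C1)c1cc(=O)c2c(O)cc(O)cc2o1
F6 | step 2 | 7-O-pivaloyl-1'-O-methylprotoapigenone | CC(C)(C)C(=O)Oc1cc(O)c2c(c1)oc(cc2=O)C1(OC)C=CC(=O)C=C1
F7 | step 2 | 1'-methoxy adduct (racemic diastereomer mixture, not isolated) | CC(C)(C)C(=O)Oc1cc(O)c2c(c1)oc(cc2=O)C1(OC)C=CC(=O)CC1c1c(OC)cc(OC)c2c1oc(cc2=O)-c1ccc(OC)cc1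
F0 | step 5 | none | none
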